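**Retrosynthetic overview**

1. The ten-membered ring is formed last (second ring) at C9–C10 by an intramolecular nickel-catalysed reductive coupling of a (Z)-alkenyl iodide with the primary iodide of an iodohydrin. It replaces RCM or a macrocyclic allylation, leaves 8-OH free and gives the target directly.
2. The γ-lactone is formed first: an intermolecular chromium-mediated 2-(methoxycarbonyl)allylation/lactonisation joins C6–C7 between a (Z)-4-hydroxy-enal (as its lactol) and a Baylis–Hillman bromide from (R)-glyceraldehyde acetonide. C8 comes from the chiral pool and steers C6 and C7.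
3. The C4=C5 geometry (C15 cis to C6) and the C15 oxygen come from a 3-substituted furan used as a latent (Z)-2-ene-1,4-dioxygenated unit (singlet oxygen, NaBH4, i-Bu2AlH).
4. C2 is set by Noyori transfer hydrogenation of a furyl ynone; the Z-C1=C10 iodide by hydroxyl-directed trans-hydroalumination/iodination.
5. 15-OAc and the 2-O-tigloyl group are installed before ring closure; the acetonide is then converted into the iodohydrin.

Assumption: the target is the (2S,6R,7R,8R) enantiomer defined by the SMILES (germacrane locants C1–C15 are used in the explanations), and 2-(furan-3-yl)acetic acid, prop-1-ynylmagnesium bromide and (R)-glyceraldehyde acetonide are purchased.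

**Step 1**
Reactants: 1 2-(furan-3-yl)acetic acid
Product: 3 2-(furan-3-yl)-N-methoxy-N-methylacetamide, via acyl imidazole 2 (not isolated)
Conditions: 1,1'-carbonyldiimidazole, CH2Cl2, 25 °C; then MeNHOMe·HCl, 25 °C
Reagents that add atoms: N,O-dimethylhydroxylamine hydrochloride (CNOC.Cl)
Why: Carbonyldiimidazole activation gives the acyl imidazole, which acylates the hydroxylamine (Weinreb amide formation); no stereocentre is involved.

**Step 2**
Reactants: 3 2-(furan-3-yl)-N-methoxy-N-methylacetamide; 4 prop-1-ynylmagnesium bromide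
Product: 5 1-(furan-3-yl)pent-3-yn-2-one
Conditions: THF, −78 → 0 °C; aq. NH4Cl at −78 °C
Reagents that add atoms: none
Why: Weinreb ketone synthesis, in which magnesium chelation of the tetrahedral adduct prevents over-addition and the ynone is released only on cold aqueous quench.

**Step 3**
Reactants: 5 1-(furan-3-yl)pent-3-yn-2-one
Product: 6 (2S)-1-(furan-3-yl)pent-3-yn-2-ol
Conditions: Ru[(S,S)-TsDPEN](p-cymene) (1 mol %), i-PrOH, 25 °C
Reagents that add atoms: none
Why: Noyori asymmetric transfer hydrogenation of an alkynyl ketone, in which the (S,S)-catalyst places the alkynyl group in the position an aryl group normally takes and delivers hydride to give the (S)-propargylic alcohol (this sets C2).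

**Step 4**
Reactants: 6 (2S)-1-(furan-3-yl)pent-3-yn-2-ol
Product: 8 (2S,3Z)-1-(furan-3-yl)-4-iodopent-3-en-2-ol, via vinylalanate 7 (not isolated)
Conditions: NaAlH2(OCH2CH2OMe)2, THF, 0 → 25 °C; then I2, −78 °C
Reagents that add atoms: iodine (II)
Why: Hydroxyl-directed trans-hydroalumination of the propargylic alcohol puts aluminium on the distal alkyne carbon and iodinolysis with retention gives the (Z)-3-iodoallylic alcohol (Corey-type hydroalumination–iodination), which fixes the later C1=C10 geometry.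

**Step 5**
Reactants: 8 (2S,3Z)-1-(furan-3-yl)-4-iodopent-3-en-2-ol
Product: 10 5-hydroxy-4-[(2S,3Z)-2-hydroxy-4-iodopent-3-en-1-yl]furan-2(5H)-one, via endoperoxide 9 (not isolated)
Conditions: O2, visible light, tetraphenylporphyrin (cat.), i-Pr2NEt, CH2Cl2, −78 °C
Reagents that add atoms: dioxygen (O=O)
Why: [4+2] cycloaddition of singlet oxygen to the furan followed by Kornblum–DeLaMare fragmentation, in which the hindered base removes the less hindered bridgehead proton, gives the 4-substituted 5-hydroxybutenolide regioselectively; the iodoalkene reacts far more slowly than the furan.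

**Step 6**
Reactants: 10 5-hydroxy-4-[(2S,3Z)-2-hydroxy-4-iodopent-3-en-1-yl]furan-2(5H)-one
Product: 12 4-[(2S,3Z)-2-hydroxy-4-iodopent-3-en-1-yl]furan-2(5H)-one, via hydroxy acid 11 (not isolated)
Conditions: NaBH4, EtOH, 0 °C; then 1 M HCl, 25 °C
Reagents that add atoms: none
Why: Borohydride reduces the ring-opened formyl carboxylate and acidification relactonises the (Z)-hydroxy acid (reduction–lactonisation), so C15 sits at the alcohol level inside a ring that locks the C4=C5 geometry.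

**Step 7**
Reactants: 12 4-[(2S,3Z)-2-hydroxy-4-iodopent-3-en-1-yl]furan-2(5H)-one
Product: 13 4-[(2S,3Z)-2-hydroxy-4-iodopent-3-en-1-yl]-2,5-dihydrofuran-2-ol
Conditions: i-Bu2AlH (2.2 equiv), CH2Cl2, −78 °C
Reagents that add atoms: none
Why: Partial lactone reduction stops at the aluminium hemiacetal at low temperature and gives the lactol, a masked (Z)-4-hydroxy-enal with C6 at the aldehyde level.

**Step 8**
Reactants: 14 (4R)-2,2-dimethyl-1,3-dioxolane-4-carbaldehyde; 15 methyl acrylate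
Product: 16 methyl 2-{[(4R)-2,2-dimethyl-1,3-dioxolan-4-yl](hydroxy)methyl}prop-2-enoate
Conditions: DABCO (0.5 equiv), 1,4-dioxane/H2O, 25 °C
Reagents that add atoms: none
Why: Morita–Baylis–Hillman reaction; the new carbinol centre becomes sp2 in the next step, so its configuration does not matter.

**Step 9**
Reactants: 16 methyl 2-{[(4R)-2,2-dimethyl-1,3-dioxolan-4-yl](hydroxy)methyl}prop-2-enoate
Product: 17 methyl (2Z)-2-(bromomethyl)-3-[(4S)-2,2-dimethyl-1,3-dioxolan-4-yl]prop-2-enoate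
Conditions: NBS, Me2S, CH2Cl2, 0 → 25 °C
Reagents that add atoms: N-bromosuccinimide (O=C1CCC(=O)N1Br)
Why: The Corey–Kim-type bromosulfonium reagent converts the Baylis–Hillman alcohol into the rearranged primary allylic bromide (SN2' substitution), the favoured (Z)-isomer; the dioxolane centre is untouched and its descriptor changes only through the priority rules.

**Step 10**
Reactants: 13 4-[(2S,3Z)-2-hydroxy-4-iodopent-3-en-1-yl]-2,5-dihydrofuran-2-ol; 17 methyl (2Z)-2-(bromomethyl)-3-[(4S)-2,2-dimethyl-1,3-dioxolan-4-yl]prop-2-enoate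
Product: 20 (4S,5R)-4-[(4S)-2,2-dimethyl-1,3-dioxolan-4-yl]-5-[(1Z,4S,5Z)-4-hydroxy-2-(hydroxymethyl)-6-iodohepta-1,5-dien-1-yl]-3-methylideneoxolan-2-one, via allylchromium dichloride 18 (not isolated), via hydroxy ester 19 (not isolated)
Conditions: CrCl2 (5 equiv), THF, 25 °C; then PPTS (cat.), CH2Cl2, 25 °C
Reagents that add atoms: none
Why: Nozaki–Hiyama-type chromium allylation of the open hydroxy-enal form through a chair transition state of the equilibrated E-allylchromium gives the anti adduct (trans-lactone after acid-catalysed lactonisation), and with H-8 eclipsing the olefin to avoid allylic strain the aldehyde adds anti to the C8–C9 bond of the dioxolane, which sets C6 and C7 from the chiral-pool centre C8.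

**Step 11**
Reactants: 20 (4S,5R)-4-[(4S)-2,2-dimethyl-1,3-dioxolan-4-yl]-5-[(1Z,4S,5Z)-4-hydroxy-2-(hydroxymethyl)-6-iodohepta-1,5-dien-1-yl]-3-methylideneoxolan-2-one
Product: 21 (4S,5R)-5-[(1Z,4S,5Z)-2-(acetoxymethyl)-4-hydroxy-6-iodohepta-1,5-dien-1-yl]-4-[(4S)-2,2-dimethyl-1,3-dioxolan-4-yl]-3-methylideneoxolan-2-one
Conditions: AcCl (1.1 equiv), 2,4,6-collidine, CH2Cl2, −78 °C
Reagents that add atoms: acetyl chloride (CC(Cl)=O)
Why: Chemoselective acylation, since acetyl chloride with collidine at low temperature acetylates the unhindered primary allylic hydroxyl much faster than the secondary one.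

**Step 12**
Reactants: 21 (4S,5R)-5-[(1Z,4S,5Z)-2-(acetoxymethyl)-4-hydroxy-6-iodohepta-1,5-dien-1-yl]-4-[(4S)-2,2-dimethyl-1,3-dioxolan-4-yl]-3-methylideneoxolan-2-one
Product: 22 (4S,5R)-5-[(1Z,4S,5Z)-2-(acetoxymethyl)-6-iodo-4-{[(2E)-2-methylbut-2-enoyl]oxy}hepta-1,5-dien-1-yl]-4-[(4S)-2,2-dimethyl-1,3-dioxolan-4-yl]-3-methylideneoxolan-2-one
Conditions: tigloyl chloride, pyridine, DMAP (cat.), CH2Cl2, 0 → 25 °C
Reagents that add atoms: tigloyl chloride (C/C=C(\C)C(Cl)=O)
Why: DMAP-catalysed acylation of the only remaining hydroxyl proceeds with retention at C2, and the tiglate is the stable E isomer so no isomerisation is expected.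

**Step 13**
Reactants: 22 (4S,5R)-5-[(1Z,4S,5Z)-2-(acetoxymethyl)-6-iodo-4-{[(2E)-2-methylbut-2-enoyl]oxy}hepta-1,5-dien-1-yl]-4-[(4S)-2,2-dimethyl-1,3-dioxolan-4-yl]-3-methylideneoxolan-2-one
Product: 23 (4R,5R)-5-[(1Z,4S,5Z)-2-(acetoxymethyl)-6-iodo-4-{[(2E)-2-methylbut-2-enoyl]oxy}hepta-1,5-dien-1-yl]-4-[(1S)-1,2-dihydroxyethyl]-3-methylideneoxolan-2-one
Conditions: AcOH/H2O (4:1), 40 °C
Reagents that add atoms: none
Why: Acid-catalysed hydrolysis of the isopropylidene acetal (acetal deprotection) leaves the esters and the lactone intact; the ring descriptor changes only through the priority rules.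

**Step 14**
Reactants: 23 (4R,5R)-5-[(1Z,4S,5Z)-2-(acetoxymethyl)-6-iodo-4-{[(2E)-2-methylbut-2-enoyl]oxy}hepta-1,5-dien-1-yl]-4-[(1S)-1,2-dihydroxyethyl]-3-methylideneoxolan-2-one
Product: 24 (4R,5R)-5-[(1Z,4S,5Z)-2-(acetoxymethyl)-6-iodo-4-{[(2E)-2-methylbut-2-enoyl]oxy}hepta-1,5-dien-1-yl]-4-[(1S)-1-hydroxy-2-iodoethyl]-3-methylideneoxolan-2-one
Conditions: PPh3, I2, imidazole, CH2Cl2, 0 °C
Reagents that add atoms: iodine (II)
Why: Garegg–Samuelsson (Appel-type) iodination, in which the preformed iodophosphonium reagent activates the less hindered primary hydroxyl and iodide displaces it, so the C8 carbinol keeps its configuration.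

**Step 15**
Reactants: 24 (4R,5R)-5-[(1Z,4S,5Z)-2-(acetoxymethyl)-6-iodo-4-{[(2E)-2-methylbut-2-enoyl]oxy}hepta-1,5-dien-1-yl]-4-[(1S)-1-hydroxy-2-iodoethyl]-3-methylideneoxolan-2-one
Product: 25 (2S,6R,7R,8R)-15-acetoxy-8-hydroxy-2-[(2E)-2-methylbut-2-enoyloxy]germacra-1(10),4,11(13)-trien-12,6-olide (CNP0129394.2)
Conditions: NiI2 (30 mol %), 4,4'-di-tert-butyl-2,2'-bipyridine (30 mol %), Mn (4 equiv), NaI, DMA, 40 °C, 2 mM (syringe pump)
Reagents that add atoms: none
Why: Proposed new method: intramolecular nickel-catalysed reductive cross-electrophile coupling, in which zerovalent nickel inserts into the alkenyl C–I bond with retention of the Z geometry, monovalent nickel abstracts iodine from the primary iodide, the C9 radical is captured by the tethered alkenylnickel and reductive elimination from trivalent nickel forms C9–C10 and the ten-membered ring with the β-hydroxyl left free; the closest known chemistry is the intermolecular nickel/manganese coupling of alkenyl halides with alkyl halides and the coupling of aryl or alkenyl halides with epoxides that runs through iodohydrins; no stereocentre is formed.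

**Compound list**

1 | 2-(furan-3-yl)acetic acid | OC(=O)Cc1ccoc1 | starting material
2 | 1-[2-(furan-3-yl)acetyl]imidazole | O=C(Cc1ccoc1)n1ccnc1 | intermediate
3 | 2-(furan-3-yl)-N-methoxy-N-methylacetamide | CON(C)C(=O)Cc1ccoc1 | intermediate
4 | prop-1-ynylmagnesium bromide | CC#C[Mg]Br | starting material
5 | 1-(furan-3-yl)pent-3-yn-2-one | CC#CC(=O)Cc1ccoc1 | intermediate
6 | (2S)-1-(furan-3-yl)pent-3-yn-2-ol | CC#C[C@@H](O)Cc1ccoc1 | intermediate
7 | cyclic sodium vinylalanate of 6 (Al bound to the C2 oxygen and to C4 of the pentenyl chain, two 2-methoxyethoxy groups on Al) | C/C1=C/[C@H](Cc2ccoc2)O[Al-]1(OCCOC)OCCOC.[Na+] | intermediate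
8 | (2S,3Z)-1-(furan-3-yl)-4-iodopent-3-en-2-ol | C/C(I)=C/[C@@H](O)Cc1ccoc1 | intermediate
9 | 5-[(2S,3Z)-2-hydroxy-4-iodopent-3-en-1-yl]-2,3,7-trioxabicyclo[2.2.1]hept-5-ene | C/C(I)=C/[C@@H](O)CC1=CC2OOC1O2 | intermediate
10 | 5-hydroxy-4-[(2S,3Z)-2-hydroxy-4-iodopent-3-en-1-yl]furan-2(5H)-one (hemiacetal epimers) | C/C(I)=C/[C@@H](O)CC1=CC(=O)OC1O | intermediate
11 | (2Z)-4-hydroxy-3-[(2S,3Z)-2-hydroxy-4-iodopent-3-en-1-yl]but-2-enoic acid | C/C(I)=C/[C@@H](O)C/C(CO)=C/C(O)=O | intermediate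
12 | 4-[(2S,3Z)-2-hydroxy-4-iodopent-3-en-1-yl]furan-2(5H)-one | C/C(I)=C/[C@@H](O)CC1=CC(=O)OC1 | intermediate
13 | 4-[(2S,3Z)-2-hydroxy-4-iodopent-3-en-1-yl]-2,5-dihydrofuran-2-ol (anomers) | C/C(I)=C/[C@@H](O)CC1=CC(O)OC1 | intermediate
14 | (4R)-2,2-dimethyl-1,3-dioxolane-4-carbaldehyde | O=C[C@H]1COC(C)(C)O1 | starting material
15 | methyl acrylate | C=CC(=O)OC | starting material
16 | methyl 2-{[(4R)-2,2-dimethyl-1,3-dioxolan-4-yl](hydroxy)methyl}prop-2-enoate (carbinol epimers) | C=C(C(=O)OC)C(O)[C@H]1COC(C)(C)O1 | intermediate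
17 | methyl (2Z)-2-(bromomethyl)-3-[(4S)-2,2-dimethyl-1,3-dioxolan-4-yl]prop-2-enoate | COC(=O)/C(CBr)=C/[C@H]1COC(C)(C)O1 | intermediate
18 | dichloro{3-[(4S)-2,2-dimethyl-1,3-dioxolan-4-yl]-2-(methoxycarbonyl)prop-2-en-1-yl}chromium | COC(=O)C(C[Cr](Cl)Cl)=C[C@H]1COC(C)(C)O1 | intermediate
19 | methyl (3S,4R,5Z,8S,9Z)-3-[(4S)-2,2-dimethyl-1,3-dioxolan-4-yl]-4,8-dihydroxy-6-(hydroxymethyl)-10-iodo-2-methylideneundeca-5,9-dienoate | COC(=O)C(=C)[C@@H]([C@H](O)/C=C(\CO)C[C@H](O)/C=C(/C)I)[C@H]1COC(C)(C)O1 | intermediate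
20 | (4S,5R)-4-[(4S)-2,2-dimethyl-1,3-dioxolan-4-yl]-5-[(1Z,4S,5Z)-4-hydroxy-2-(hydroxymethyl)-6-iodohepta-1,5-dien-1-yl]-3-methylideneoxolan-2-one | C=C1C(=O)O[C@H](/C=C(\CO)C[C@H](O)/C=C(/C)I)[C@H]1[C@H]2COC(C)(C)O2 | intermediate
21 | (4S,5R)-5-[(1Z,4S,5Z)-2-(acetoxymethyl)-4-hydroxy-6-iodohepta-1,5-dien-1-yl]-4-[(4S)-2,2-dimethyl-1,3-dioxolan-4-yl]-3-methylideneoxolan-2-one | C=C1C(=O)O[C@H](/C=C(\COC(C)=O)C[C@H](O)/C=C(/C)I)[C@H]1[C@H]2COC(C)(C)O2 | intermediate
22 | (4S,5R)-5-[(1Z,4S,5Z)-2-(acetoxymethyl)-6-iodo-4-{[(2E)-2-methylbut-2-enoyl]oxy}hepta-1,5-dien-1-yl]-4-[(4S)-2,2-dimethyl-1,3-dioxolan-4-yl]-3-methylideneoxolan-2-one | C=C1C(=O)O[C@H](/C=C(\COC(C)=O)C[C@H](OC(=O)/C(C)=C/C)/C=C(/C)I)[C@H]1[C@H]2COC(C)(C)O2 | intermediate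
23 | (4R,5R)-5-[(1Z,4S,5Z)-2-(acetoxymethyl)-6-iodo-4-{[(2E)-2-methylbut-2-enoyl]oxy}hepta-1,5-dien-1-yl]-4-[(1S)-1,2-dihydroxyethyl]-3-methylideneoxolan-2-one | C=C1C(=O)O[C@H](/C=C(\COC(C)=O)C[C@H](OC(=O)/C(C)=C/C)/C=C(/C)I)[C@H]1[C@H](O)CO | intermediate
24 | (4R,5R)-5-[(1Z,4S,5Z)-2-(acetoxymethyl)-6-iodo-4-{[(2E)-2-methylbut-2-enoyl]oxy}hepta-1,5-dien-1-yl]-4-[(1S)-1-hydroxy-2-iodoethyl]-3-methylideneoxolan-2-one | C=C1C(=O)O[C@H](/C=C(\COC(C)=O)C[C@H](OC(=O)/C(C)=C/C)/C=C(/C)I)[C@H]1[C@H](O)CI | intermediate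
25 | (2S,6R,7R,8R)-15-acetoxy-8-hydroxy-2-[(2E)-2-methylbut-2-enoyloxy]germacra-1(10),4,11(13)-trien-12,6-olide (1(10)Z; C15 cis to C6) | C=C1C(=O)O[C@@H]2/C=C(\COC(C)=O)C[C@H](OC(=O)/C(C)=C/C)/C=C(/C)C[C@@H](O)[C@@H]12 | target

**Totals**

Total step count: 15. Longest linear sequence: 13 steps (1 → 25 through steps 1–7 and 10–15); steps 8 and 9 make the side fragment 17.

**Three steps most likely to fail**

Step 15 (macrocyclisation). The ring is strained, reduction or oligomerisation of the C9 radical can compete, and low-valent nickel can ionise the allylic esters or engage the methylene lactone. Fallback, from 24 back to 25: the radical closure is replaced by a polar, stepwise one. Compound 24 is silylated (Et3SiOTf, 2,6-lutidine) to the triethylsilyl ether F1. Zinc dust with LiCl inserts selectively into the primary C–I bond to give the alkylzinc iodide F2. An intramolecular Negishi coupling (Pd(OAc)2, SPhos, THF, high dilution) then gives the silylated macrocycle F3, and HF·pyridine releases 25.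

Step 10 (chromium allylation). The anti outcome depends on equilibration of the allylchromium, the facial sense rests on a transition-state model, and the lactol can dehydrate back to a furan. Fallback, from 14 back to 20: a boron reagent of fixed geometry replaces the chromium reagent. Aldehyde 14 is homologated (Ohira–Bestmann reagent, K2CO3, MeOH) to the alkyne F4. Carboxylation (n-BuLi, ClCO2Me) gives the ynoate F5. Syn-hydrocupration (i-Bu2AlH, MeCu, HMPA) with trapping by ICH2Bpin gives the allylboronate F6, in which C8 is cis to the ester. Heating F6 with lactol 13 in toluene at 80 °C is a closed chair allylboration that can only give the anti adduct; aqueous work-up gives hydroxy ester 19, which lactonises (PPTS) to 20.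

Step 5 (photo-oxygenation). Singlet oxygen may also attack the iodoalkene in an ene reaction, and the base-directed regiochemistry may be incomplete. Fallback, from 8 back to 12: the oxygen is introduced by C–H borylation instead. [Ir(OMe)(cod)]2 with 4,4'-di-tert-butyl-2,2'-bipyridine and B2pin2 borylates 8 at the unhindered furan α-position to give the furyl boronate F7. Oxidation with NaBO3·4H2O gives the 2-hydroxyfuran F8, which tautomerises (Et3N) to butenolide 12, so 10 and 11 are bypassed.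

**Further compounds**

F1 | step 15 | 8-O-triethylsilyl ether of 24 | C=C1C(=O)O[C@H](/C=C(\COC(C)=O)C[C@H](OC(=O)/C(C)=C/C)/C=C(/C)I)[C@H]1[C@H](O[Si](CC)(CC)CC)CI
F2 | step 15 | alkylzinc iodide from F1 (C9–ZnI) | C=C1C(=O)O[C@H](/C=C(\COC(C)=O)C[C@H](OC(=O)/C(C)=C/C)/C=C(/C)I)[C@H]1[C@H](O[Si](CC)(CC)CC)C[Zn]I
F3 | step 15 | 8-O-triethylsilyl ether of 25 | C=C1C(=O)O[C@@H]2/C=C(\COC(C)=O)C[C@H](OC(=O)/C(C)=C/C)/C=C(/C)C[C@@H](O[Si](CC)(CC)CC)[C@@H]12
F4 | step 10 | (4S)-4-ethynyl-2,2-dimethyl-1,3-dioxolane | C#C[C@H]1COC(C)(C)O1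
F5 | step 10 | methyl 3-[(4S)-2,2-dimethyl-1,3-dioxolan-4-yl]prop-2-ynoate | COC(=O)C#C[C@H]1COC(C)(C)O1
F6 | step 10 | methyl (2Z)-3-[(4S)-2,2-dimethyl-1,3-dioxolan-4-yl]-2-[(4,4,5,5-tetramethyl-1,3,2-dioxaborolan-2-yl)methyl]prop-2-enoate | COC(=O)/C(CB1OC(C)(C)C(C)(C)O1)=C\[C@H]2COC(C)(C)O2
F7 | step 5 | (2S,3Z)-4-iodo-1-[5-(4,4,5,5-tetramethyl-1,3,2-dioxaborolan-2-yl)furan-3-yl]pent-3-en-2-ol | C/C(I)=C/[C@@H](O)Cc1coc(B2OC(C)(C)C(C)(C)O2)c1
F8 | step 5 | 4-[(2S,3Z)-2-hydroxy-4-iodopent-3-en-1-yl]furan-2-ol | C/C(I)=C/[C@@H](O)Cc1coc(O)c1
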